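**Retrosynthetic overview**

1. Target 6 is acyclic and achiral. Its acid and alcohol halves are the same 3-(3,4-dimethoxyphenyl)propyl unit at two oxidation levels; no ring is formed, and both benzene rings are bought intact as 4.
2. Key disconnection: both aryl–CH2 bonds at once, giving two electrophilic aryl carbons (2 × 4-bromoveratrole 4) and a C3–O–C(=O)–C2 bis-nucleophile 5. The acyl arm of 5 is an ester homoenolate (β-zincio ester, d3) and the alkoxy arm is the d3 synthon ⁻CH2CH2CH2O–.
3. 5 ⇒ dibromide 3 by double zinc insertion, which inverts the polarity of two carbons that are electrophilic in 3.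
4. 3 ⇒ ester C–O disconnection to 3-bromopropan-1-ol 1 and 3-bromopropanoyl chloride 2.
5. Order: ester linker first, then both aryl rings attached last in one pot. (Compound numbers follow the forward route.)

Assumption: the target has no stereocentre or stereogenic double bond, so "single enantiomer" needs no stereocontrol. Because the route has only two steps, the risk ranking lists the two independent stages of step 2 separately, then step 1.

**Route**

Step 1
Reactants: 1 3-bromopropan-1-ol; 2 3-bromopropanoyl chloride (1.1 equiv)
Product: 3 3-bromopropyl 3-bromopropanoate
Conditions: CH2Cl2, 0 °C → rt, slow N2 sweep to remove HCl, no amine base; cold aq. NaHCO3 wash, short-path distillation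
Reagents that add atoms: none
Why: Alcoholysis of an acid chloride (nucleophilic acyl substitution) is fast without base, and leaving out amine base avoids E1cB loss of HBr from the β-bromo acyl unit to the acrylate; no stereocentre is formed.

Step 2
Reactants: 3 3-bromopropyl 3-bromopropanoate; 4 4-bromo-1,2-dimethoxybenzene (4-bromoveratrole, 2.4 equiv)
Product: 6 3-(3,4-dimethoxyphenyl)propyl 3-(3,4-dimethoxyphenyl)propanoate (target), via bis(bromozinc) homoenolate reagent 5 (not isolated)
Conditions: Zn dust (3 equiv, activated with BrCH2CH2Br/TMSCl), LiCl (3 equiv), THF, 50 °C; titrate (I2), decant from excess Zn onto 4, Pd(OAc)2 (2 mol%), SPhos (4 mol%), THF, rt → 50 °C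
Reagents that add atoms: none
Why: LiCl-promoted direct zinc insertion into both primary C–Br bonds gives a chelate-stabilised β-zincio ester (zinc homoenolate) and a 3-acyloxypropylzinc, both too weakly nucleophilic to attack the internal ester, and a double Pd/SPhos Negishi sp3–sp2 cross-coupling then joins each zinc-bearing CH2 to the electrophilic aryl carbon of 4 faster than β-hydride elimination; no stereocentre is formed.

**Compound list**

1 | 3-bromopropan-1-ol | OCCCBr | starting material
2 | 3-bromopropanoyl chloride | O=C(Cl)CCBr | starting material
3 | 3-bromopropyl 3-bromopropanoate | BrCCCOC(=O)CCBr | intermediate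
4 | 4-bromo-1,2-dimethoxybenzene (4-bromoveratrole) | COc1ccc(Br)cc1OC | starting material
5 | 3-(bromozincio)propyl 3-(bromozincio)propanoate, bis(bromozinc) homoenolate reagent | Br[Zn]CCCOC(=O)CC[Zn]Br | intermediate (not isolated)
6 | 3-(3,4-dimethoxyphenyl)propyl 3-(3,4-dimethoxyphenyl)propanoate (CNP0122973.0) | COc1ccc(CCCOC(=O)CCc2ccc(OC)c(OC)c2)cc1OC | target

**Totals**

Total step count: 2. Longest linear sequence: 2 (1 or 2 → 3 → 6).

**Steps most likely to fail, with fallbacks**

1. Step 2, coupling stage. Both C–Zn ends must couple; protodezincation or β-hydride elimination at one end would give mono-arylated, acrylate or propyl-ester by-products. The fallback sets out from 4 and comes back at 6. It makes both halves from one single homoenolate coupling, since they are the same aryl-C3 unit at two oxidation levels. Compound 4 is coupled under the same Pd(OAc)2/SPhos conditions with commercial (3-ethoxy-3-oxopropyl)zinc bromide (CCOC(=O)CC[Zn]Br, 0.5 M in THF) to give ethyl 3-(3,4-dimethoxyphenyl)propanoate F1. About half of this ester is reduced with LiAlH4 in THF at 0 °C to 3-(3,4-dimethoxyphenyl)propan-1-ol F2. The ester and the alcohol are then joined by Bu2SnO-catalysed transesterification in refluxing toluene, with ethanol distilled off, to give 6.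

2. Step 2, insertion stage. The bis-zinc reagent 5 may not form cleanly: the unactivated bromopropyl arm may insert slowly, the β-bromo ester arm may eliminate, or Wurtz coupling may intervene. The fallback sets out from 3 and comes back at 6, and avoids any stoichiometric organometallic. Compound 3 is converted with NaI in acetone (rt, dark) into 3-iodopropyl 3-iodopropanoate F3. This is coupled directly with 4 by nickel-catalysed reductive cross-electrophile coupling (NiI2·glyme 10 mol%, 4,4'-di-tert-butyl-2,2'-bipyridine 10 mol%, pyridine 10 mol%, Mn powder, DMPU, 60 °C). Alkyl radicals from the C–I bonds are captured by the arylnickel(II) species, giving 6.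

3. Step 1. Partial loss of HBr during acylation or work-up would give mixtures of 3 with acrylate esters. The fallback sets out from 1 and comes back at 3, and turns the failure product into the intermediate. Compound 1 is esterified with acrylic acid (cat. TsOH, hydroquinone, toluene, Dean–Stark) to 3-bromopropyl acrylate F4. Anhydrous HBr in CH2Cl2 at 0 °C then adds in conjugate fashion to give 3. A contaminated batch from step 1 can be treated with HBr in the same way.

**Further compounds**

F1 | step 2 | ethyl 3-(3,4-dimethoxyphenyl)propanoate | CCOC(=O)CCc1ccc(OC)c(OC)c1
F2 | step 2 | 3-(3,4-dimethoxyphenyl)propan-1-ol | OCCCc1ccc(OC)c(OC)c1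
F3 | step 2 | 3-iodopropyl 3-iodopropanoate | ICCCOC(=O)CCI
F4 | step 1 | 3-bromopropyl acrylate | C=CC(=O)OCCCBr
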